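Time in a vessel acts on target through what stands beside it, so the first thing to find is a ratio that time does not move.

| flask | substrate | enzyme | remark | time |
|---|---|---|---|---|
| zeta | 0.10 M | 10 µM | run made earlier |  |
| eta | 0.10 M | 6.7 µM | run made earlier |  |
| gamma | 0.10 M | 15 µM | run made earlier |  |
| theta | 0.20 M | 10 µM | run made earlier |  |
| east | 0.10 M | 10 µM | one stirred flow tank at steady state, fed with the mixture as stated, mean residence time 5.0 d |  |
| north | 0.10 M | 10 µM | everything together in a closed stirred flask, run for 5.0 d | 5.0 d |
| south-west | 0.10 M | 10 µM | one stirred flow tank at steady state, fed with the mixture as stated, mean residence time 25.0 d |  |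
| south-east | 0.10 M | 10 µM | plug flow through a tube for 5.0 d, no back-mixing | 5.0 d |

| run | time / d | target / % | over-reaction product / % | substrate / % |
|---|---|---|---|---|
| zeta | 0.625 | 39.8 | 0.1 | 59.1 |
| zeta | 1.25 | 72.8 | 4.2 | 23.8 |
| zeta | 2.00 | 81.2 | 17.3 | 0.6 |
| zeta | 3.00 | 60.5 | 38.4 | 0 |
| zeta | 4.00 | 49.2 | 51.2 | 0 |
| zeta | 5.00 | 42.2 | 57.8 | 0 |
| eta | 0.250 | 12.0 | 0.8 | 89.8 |
| eta | 0.333 | 14.9 | 0.4 | 85.2 |
| eta | 0.500 | 22.9 | 0.3 | 76.8 |
| eta | 0.833 | 35.8 | 0.4 | 64.2 |
| eta | 1.25 | 52.1 | 0.9 | 45.8 |
| eta | 2.08 | 77.7 | 5.4 | 17.2 |
| eta | 3.00 | 83.2 | 16.0 | 1.7 |
| gamma | 0.417 | 41.1 | 0.1 | 58.0 |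
| gamma | 0.833 | 72.2 | 4.3 | 23.6 |
| gamma | 1.25 | 82.6 | 15.3 | 2.1 |
| gamma | 1.67 | 67.7 | 31.7 | 0.8 |
| gamma | 2.00 | 57.4 | 43.2 | 0 |
| gamma | 2.50 | 47.0 | 52.5 | 0 |
| gamma | 3.00 | 39.6 | 59.7 | 0.2 |
| theta | 0.250 | 9.8 | 0 | 91.5 |
| theta | 0.417 | 15.1 | 0 | 85.9 |
| theta | 0.833 | 28.9 | 0 | 70.6 |
| theta | 1.67 | 56.6 | 1.0 | 43.5 |
| theta | 3.00 | 83.2 | 9.9 | 5.8 |

(standard deviation of a reading: 0.5 percentage points)

- the stated concentrations are those of everything mixed, before any reaction; amounts are the same in each set-up
- the earlier runs were made in a closed, stirred flask

- the set-up with the highest share of target in all that became target or over-reaction product, at the outlet or at the end ("none" if the first two lie within 2 percentage points) (east / north / south-west / south-east / none)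
- share of target in all that became target or over-reaction product, at the outlet or at the end, east
- share of target in all that became target or over-reaction product, at the outlet or at the end, north
- share of target in all that became target or over-reaction product, at the outlet or at the end, south-west
- share of target in all that became target or over-reaction product, at the outlet or at the end, south-east

One enzyme both makes target from substrate and over-reacts target, so its amount should cancel from the ratio of the two rates, each taken per unit of its own concentration. That ratio, the selectivity factor, can be frozen. Integrated over a closed run down to substrate share a, with target taken as what the substrate has lost, it is over-reaction product divided by (a − 1 − ln a). The eta run at 2.08 d reads 0.0579, and the zeta run, with more enzyme, reads 0.0624.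

In a stirred tank, with s the share of substrate left, over-reaction product per target is the exposure number N = selectivity factor × (1 − s)/s, and the share of target is 1/(1 + N). But s needs the enzyme. The theta run reads a top rate of 0.0717 M/d, the eta tail a half-rate substrate level of 0.0124 M, and the zeta tail an enzyme death of 0.298 /d, assumed to strike unoccupied enzyme. My reckoning, with the fed substrate taken as turned over by the enzyme still working in the tank, then gives s of 11.9% in east and 6.19% in south-west, about half, so in this reckoning N needs the enzyme death as well as the residence time. The shares come to 70.1% in east and 53.3% in south-west. North and south-east repeat the zeta history, at 42.2%, so east stands highest.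

The forecast names east, with 58%, 42.2%, 45% and 42.2% for east, north, south-west and south-east, lower than my tanks, holding that “residual substrate shields target”.

The simulation gives east as the best set-up, with 62.0% for east, 42.3% for north, 48.0% for south-west and 42.3% for south-east.

    substrate + enzyme ⇌ complex (K = 160 /M, k = 99000 /M/h)
    enzyme + target → enzyme + over-reaction product (k = 1900 /M/h)
    enzyme → spent catalyst (k = 0.0150 /h)
    complex → enzyme + target (k = 310 /h)

The east tank holds 0.00856 M of substrate, less than the 0.0119 M reckoned. The frozen factor with that level gives 61.8%.

The neighbour of south-east charged with 0.25 M keeps 0.012% of its substrate at 5.00 d. The closed-run form, target = (a^factor − a)/(1 − factor), gives 62.9% of target there, and the simulation holds 63.0% of the substrate charged as target.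

(All runs were generated by integration for an exercise, noise included.)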